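## Retrosynthetic overview

1. The target is cut into two molecules of one vinylallene ketone, a (2S,3S,4S)-2,3-epoxy-4-hydroxy-2-prenylcyclohexanone with a 6-(3-methylbuta-1,3-dienylidene) group. Their in-flask [4+2] union closes the central ring A and the spiro centre last.
2. The vinylallene ketone is traced to a 1-alkynyl-2,3-epoxycyclopentane-1,4-diol with a methoxy leaving group on the side chain. Ionization and a 1,2-shift of the ring CH2 onto the alkyne carbon expand the five-membered ring to the six-membered rings B and C and unveil the allene.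
3. The epoxy diol comes from a cis-cyclopent-2-ene-1,4-diol by hydroxyl-directed epoxidation, and that from a 2-prenyl-4-silyloxycyclopentenone plus the lithium acetylide of 3-methoxy-2-methylpent-1-en-4-yne.
4. The enone comes from (S)-4-silyloxycyclopent-2-enone by α-iodination and Stille prenylation (prenyl chloride as prenyl source). The alkyne comes from methacrolein and ethynylmagnesium bromide.
5. Ring order: cyclopentene (bought), then the epoxide, then cyclohexanone rings B and C (ring expansion), then central ring A (dimerization).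

Assumptions: the (S)-silyloxycyclopentenone is taken as commercially available. The methoxy-bearing side-chain carbon is carried racemic (epimer mixtures, centre left unspecified in SMILES), because it becomes a planar cation in step 8. TBS = tert-butyldimethylsilyl.

## Route

Step 1
Reactants: 1 methacrolein (2-methylprop-2-enal); 2 ethynylmagnesium bromide
Product: 3 rac-2-methylpent-1-en-4-yn-3-ol
Conditions: THF, 0 °C; then sat. aq NH4Cl
Reagents that add atoms: none
Why: 1,2-addition of the alkynyl Grignard reagent to the aldehyde; the new carbinol centre is racemic, which is immaterial because it is ionized in step 8.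

Step 2
Reactants: 3 rac-2-methylpent-1-en-4-yn-3-ol
Product: 4 rac-3-methoxy-2-methylpent-1-en-4-yne
Conditions: NaH, MeI, THF, 0 → 23 °C
Reagents that add atoms: iodomethane, CI
Why: Williamson ether synthesis; the methyl ether survives acetylide formation and the vanadium epoxidation and later serves as the leaving group.

Step 3
Reactants: 5 (S)-4-[(TBS)oxy]cyclopent-2-en-1-one
Product: 6 (S)-4-[(TBS)oxy]-2-iodocyclopent-2-en-1-one
Conditions: I2, pyridine, CH2Cl2, 0 → 23 °C
Reagents that add atoms: iodine, II
Why: Johnson α-iodination of an enone (pyridine conjugate addition, iodination of the enolate, elimination), which leaves C4 untouched.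

Step 4
Reactants: 7 1-chloro-3-methylbut-2-ene (prenyl chloride)
Product: 9 tributyl(3-methylbut-2-en-1-yl)stannane, via (3-methylbut-2-enyl)magnesium chloride 8 (not isolated)
Conditions: Mg, Bu3SnCl, THF, 0 → 23 °C (Barbier mode)
Reagents that add atoms: tributyltin chloride, CCCC[Sn](Cl)(CCCC)CCCC; magnesium, [Mg] (retained in 8 only)
Why: Barbier-type Grignard formation and trapping by the tin chloride, which bonds at the primary carbon of the prenyl unit.

Step 5
Reactants: 6 (S)-4-[(TBS)oxy]-2-iodocyclopent-2-en-1-one; 9 tributyl(3-methylbut-2-en-1-yl)stannane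
Product: 10 (S)-4-[(TBS)oxy]-2-(3-methylbut-2-en-1-yl)cyclopent-2-en-1-one
Conditions: Pd2(dba)3 (2.5 mol %), AsPh3, CuI (10 mol %), NMP, 23–50 °C
Reagents that add atoms: none
Why: Stille coupling: zerovalent palladium inserts into the C–I bond, and copper-assisted transmetalation with reductive elimination at the unsubstituted allyl terminus gives the linear prenyl group under neutral conditions that spare the β-silyloxy ketone and C4.

Step 6
Reactants: 4 rac-3-methoxy-2-methylpent-1-en-4-yne; 10 (S)-4-[(TBS)oxy]-2-(3-methylbut-2-en-1-yl)cyclopent-2-en-1-one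
Product: 13 (1R,4S)-1-(3-methoxy-4-methylpent-4-en-1-yn-1-yl)-2-(3-methylbut-2-en-1-yl)cyclopent-2-ene-1,4-diol, via lithium acetylide 11 (not isolated), via lithium alkoxide 12 (not isolated)
Conditions: 4, n-BuLi, THF, −78 °C; add 10, −78 °C; then TBAF (THF), −78 → 23 °C; sat. aq NH4Cl
Reagents that add atoms: n-butyllithium, [Li]CCCC (lithium retained in 11 and 12 only)
Why: 1,2-addition of a lithium acetylide to the enone carbonyl anti to the C4 silyloxy group sets C1 with its hydroxyl cis to the C4 oxygen (this centre only directs step 7 and is erased in step 8), and fluoride then cleaves the silyl ether in the same flask.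

Step 7
Reactants: 13 (1R,4S)-1-(3-methoxy-4-methylpent-4-en-1-yn-1-yl)-2-(3-methylbut-2-en-1-yl)cyclopent-2-ene-1,4-diol
Product: 14 (1S,2S,3S,4S)-2,3-epoxy-1-(3-methoxy-4-methylpent-4-en-1-yn-1-yl)-2-(3-methylbut-2-en-1-yl)cyclopentane-1,4-diol
Conditions: VO(acac)2 (5 mol %), t-BuOOH (decane, 1.2 equiv), CH2Cl2, 0 °C
Reagents that add atoms: tert-butyl hydroperoxide, CC(C)(C)OO
Why: Vanadium-catalysed hydroxyl-directed epoxidation (Sharpless–Michaelson type): the vanadate ester of the cis-1,4-diol delivers oxygen to the ring alkene on the face of both hydroxyls, setting C2 and C3 with the epoxide cis to the C4 hydroxyl, while the prenyl and isopropenyl alkenes, lacking an allylic hydroxyl, react far more slowly.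

Step 8
Reactants: 14 (1S,2S,3S,4S)-2,3-epoxy-1-(3-methoxy-4-methylpent-4-en-1-yn-1-yl)-2-(3-methylbut-2-en-1-yl)cyclopentane-1,4-diol (two molecules)
Product: 16 target spiro dimer CNP0235815.2 [(R) spiro centre; (2S,3S,4S) in rings B and C; both exocyclic alkenes Z], via vinylallene ketone 15 (not isolated)
Conditions: Sc(OTf)3 (5 mol %), 4 Å molecular sieves, CH2Cl2 (0.02 M), −40 → 0 °C; then i-Pr2NEt (0.2 equiv), concentrate, PhMe (0.3 M), 23 → 40 °C
Reagents that add atoms: none
Why: Proposed new method: Sc(OTf)3 ionizes only the doubly activated (allylic plus propargylic) methyl ether, and because the delocalized cation carries positive charge on the alkyne carbon bound to the carbinol, the ring CH2 (C5, a better migrating group than the oxygen-bearing epoxide carbon C2) shifts from C1 to that carbon as the hydroxyl collapses to the ketone, so the alkyne carbon is inserted into the ring (five- to six-membered) and the allene is unveiled with C2, C3 and C4 untouched; the closest known reactions are semipinacol ring expansions of 1-alkenyl- and 1-alkynylcycloalkanols (strained cyclobutanols) and the acid ionization of propargylic alcohols, but a 1,2-shift onto the allenyl terminus of a free propargylic cation in an unstrained cyclopentanol has not been shown; base then equilibrates the allene axis of 15 through its ynenolate and two molecules combine in a Diels–Alder dimerization (vinylallene of one as diene, bonding on its carbonyl side; ketone-conjugated allene bond of the other as dienophile, attacked anti to its isopropenyl group and anti to the C2 prenyl group), which sets the (R) spiro centre and both Z exocyclic alkenes.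

## Compound list

1 | methacrolein (2-methylprop-2-enal) | C=C(C)C=O | starting material
2 | ethynylmagnesium bromide | C#C[Mg]Br | starting material
3 | rac-2-methylpent-1-en-4-yn-3-ol | C=C(C)C(O)C#C | intermediate
4 | rac-3-methoxy-2-methylpent-1-en-4-yne | C=C(C)C(OC)C#C | intermediate
5 | (S)-4-[(tert-butyldimethylsilyl)oxy]cyclopent-2-en-1-one | O=C1C[C@H](O[Si](C)(C)C(C)(C)C)C=C1 | starting material
6 | (S)-4-[(tert-butyldimethylsilyl)oxy]-2-iodocyclopent-2-en-1-one | O=C1C[C@H](O[Si](C)(C)C(C)(C)C)C=C1I | intermediate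
7 | 1-chloro-3-methylbut-2-ene (prenyl chloride) | CC(C)=CCCl | starting material
8 | (3-methylbut-2-en-1-yl)magnesium chloride (in the flask) | CC(C)=CC[Mg]Cl | intermediate
9 | tributyl(3-methylbut-2-en-1-yl)stannane | CCCC[Sn](CCCC)(CCCC)CC=C(C)C | intermediate
10 | (S)-4-[(tert-butyldimethylsilyl)oxy]-2-(3-methylbut-2-en-1-yl)cyclopent-2-en-1-one | O=C1C[C@H](O[Si](C)(C)C(C)(C)C)C=C1CC=C(C)C | intermediate
11 | lithium acetylide of 4, (3-methoxy-4-methylpent-4-en-1-yn-1-yl)lithium (in the flask) | [Li]C#CC(OC)C(C)=C | intermediate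
12 | lithium (1R,4S)-4-[(tert-butyldimethylsilyl)oxy]-1-(3-methoxy-4-methylpent-4-en-1-yn-1-yl)-2-(3-methylbut-2-en-1-yl)cyclopent-2-en-1-olate (in the flask; alkynyl trans to the silyloxy group) | [Li]O[C@]1(C#CC(OC)C(C)=C)C[C@H](O[Si](C)(C)C(C)(C)C)C=C1CC=C(C)C | intermediate
13 | (1R,4S)-1-(3-methoxy-4-methylpent-4-en-1-yn-1-yl)-2-(3-methylbut-2-en-1-yl)cyclopent-2-ene-1,4-diol (hydroxyls cis; epimers at the methoxy carbon) | O[C@]1(C#CC(OC)C(C)=C)C[C@H](O)C=C1CC=C(C)C | intermediate
14 | (1S,2S,3S,4S)-2,3-epoxy-1-(3-methoxy-4-methylpent-4-en-1-yn-1-yl)-2-(3-methylbut-2-en-1-yl)cyclopentane-1,4-diol (both hydroxyls and the epoxide oxygen on one face; epimers at the methoxy carbon) | O[C@]1(C#CC(OC)C(C)=C)C[C@H](O)[C@@H]2O[C@@]21CC=C(C)C | intermediate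
15 | (2S,3S,4S)-2,3-epoxy-4-hydroxy-6-(3-methylbuta-1,3-dien-1-ylidene)-2-(3-methylbut-2-en-1-yl)cyclohexan-1-one (hydroxyl cis to the epoxide; allene axis not fixed; in the flask) | C=C(C)C=C=C1C[C@H](O)[C@@H]2O[C@]2(CC=C(C)C)C1=O | intermediate
16 | CNP0235815.2: ring C, a (2S,3S,4S)-2,3-epoxy-4-hydroxy-2-prenylcyclohexan-1-one, is spiro-fused at C6 (R) to central cyclohexene ring A; going round ring A from the spiro carbon: a carbon carrying a (Z)-2-methylprop-2-en-1-ylidene group (isopropenyl cis to the spiro carbon), a carbon doubly bonded (Z, ring A carbon cis to the carbonyl) to C6 of ring B [a second (2S,3S,4S)-2,3-epoxy-4-hydroxy-2-prenylcyclohexan-1-one], then CH=C(CH3)–CH2 back to the spiro carbon | C=C(C)/C=C1/C(=C2/C[C@H](O)[C@@H]3O[C@]3(CC=C(C)C)C2=O)C=C(C)C[C@@]12C[C@H](O)[C@@H]1O[C@]1(CC=C(C)C)C2=O | target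

## Step count and risks

Total steps: 8. Longest linear sequence: 5 steps (5 → 6 → 10 → 13 → 14 → 16, steps 3, 5, 6, 7, 8).

Three steps most likely to fail:

**Step 8 (proposed ring expansion and in-flask dimerization).** The risks are:
- the Lewis acid may open the epoxide instead of ionizing the ether;
- the epoxide carbon may migrate instead of the CH2;
- the prenyl alkene may capture the cationic alkyne carbon;
- the dimerization may give other face or regio isomers.

Fallback by known chemistry, setting out from 10 and coming back at 15: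
- Luche reduction of 10 (NaBH4, CeCl3·7H2O, MeOH, −78 °C; hydride anti to the silyloxy group) gives the cis allylic alcohol (1R,4S)-4-[(tert-butyldimethylsilyl)oxy]-2-(3-methylbut-2-en-1-yl)cyclopent-2-en-1-ol F1.
- Hydroxyl-directed epoxidation (VO(acac)2, t-BuOOH) gives the all-cis epoxy alcohol (1R,2R,3S,4S)-4-[(tert-butyldimethylsilyl)oxy]-2,3-epoxy-2-(3-methylbut-2-en-1-yl)cyclopentan-1-ol F2.
- Dess–Martin oxidation gives the epoxy ketone (2S,3S,4S)-4-[(tert-butyldimethylsilyl)oxy]-2,3-epoxy-2-(3-methylbut-2-en-1-yl)cyclopentan-1-one F3.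
- One-carbon ring expansion with TMSCHN2 and AlMe3 (CH2Cl2, −78 °C; the CH2 carbon migrates, not the epoxide carbon) gives the α-silyl ketone (2S,3S,4S)-4-[(tert-butyldimethylsilyl)oxy]-2,3-epoxy-2-(3-methylbut-2-en-1-yl)-6-(trimethylsilyl)cyclohexan-1-one F4. It is protodesilylated without isolation (K2CO3, MeOH) to the cyclohexanone (2S,3S,4S)-4-[(tert-butyldimethylsilyl)oxy]-2,3-epoxy-2-(3-methylbut-2-en-1-yl)cyclohexan-1-one F5.
- The lithium enolate of F5 (LiN(SiMe3)2, THF, −78 °C; only C6 can enolize) is alkynylated with the ethynylbenziodoxolone reagent 1-(3-methylbut-3-en-1-yn-1-yl)-1,2-benziodoxol-3(1H)-one. This gives the alkynyl ketone (2S,3S,4S)-4-[(tert-butyldimethylsilyl)oxy]-2,3-epoxy-6-(3-methylbut-3-en-1-yn-1-yl)-2-(3-methylbut-2-en-1-yl)cyclohexan-1-one F6.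
- TBAF removes the silyl group to give the hydroxy alkynyl ketone (2S,3S,4S)-2,3-epoxy-4-hydroxy-6-(3-methylbut-3-en-1-yn-1-yl)-2-(3-methylbut-2-en-1-yl)cyclohexan-1-one F7. Under the basic conditions it tautomerizes to the allenyl ketone 15, which dimerizes to 16 as in the second half of step 8.

**Step 6 (acetylide addition and in-flask desilylation).** The risks are enolization of 10 with β-elimination of the silyloxy group, and incomplete anti selectivity at the carbonyl. The fallback changes the order of bond formation, setting out from 6 and coming back at 13. The acetylide 11 is added to the more electrophilic iodoenone 6, where the flanking iodine reinforces anti attack. This gives the iodo carbinol (1S,4S)-4-[(tert-butyldimethylsilyl)oxy]-2-iodo-1-(3-methoxy-4-methylpent-4-en-1-yn-1-yl)cyclopent-2-en-1-ol F8. Stille coupling of F8 with 9 (Pd2(dba)3, AsPh3, CuI) gives the silyl ether carbinol (1R,4S)-4-[(tert-butyldimethylsilyl)oxy]-1-(3-methoxy-4-methylpent-4-en-1-yn-1-yl)-2-(3-methylbut-2-en-1-yl)cyclopent-2-en-1-ol F9. TBAF then gives 13.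

**Step 5 (Stille prenylation).** The risks are coupling at the substituted allyl terminus (reverse prenyl product) and decomposition of the sensitive iodoenone. The fallback builds the prenyl group in two operations, setting out from 6 and coming back at 10. Stille coupling of 6 with allyltributylstannane (same catalyst system; no regiochemical ambiguity) gives (S)-2-allyl-4-[(tert-butyldimethylsilyl)oxy]cyclopent-2-en-1-one F10. Cross-metathesis with 2-methylbut-2-ene (second-generation Grubbs catalyst RuCl2(=CHPh)(H2IMes)(PCy3), CH2Cl2, 40 °C) converts the allyl into the prenyl group and gives 10.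

## Further compounds

F1 | step 8 | (1R,4S)-4-[(tert-butyldimethylsilyl)oxy]-2-(3-methylbut-2-en-1-yl)cyclopent-2-en-1-ol | O[C@@H]1C[C@H](O[Si](C)(C)C(C)(C)C)C=C1CC=C(C)C
F2 | step 8 | (1R,2R,3S,4S)-4-[(tert-butyldimethylsilyl)oxy]-2,3-epoxy-2-(3-methylbut-2-en-1-yl)cyclopentan-1-ol | O[C@@H]1C[C@H](O[Si](C)(C)C(C)(C)C)[C@@H]2O[C@@]21CC=C(C)C
F3 | step 8 | (2S,3S,4S)-4-[(tert-butyldimethylsilyl)oxy]-2,3-epoxy-2-(3-methylbut-2-en-1-yl)cyclopentan-1-one | O=C1C[C@H](O[Si](C)(C)C(C)(C)C)[C@@H]2O[C@@]21CC=C(C)C
F4 | step 8 | (2S,3S,4S)-4-[(tert-butyldimethylsilyl)oxy]-2,3-epoxy-2-(3-methylbut-2-en-1-yl)-6-(trimethylsilyl)cyclohexan-1-one (C6 epimers) | C[Si](C)(C)C1C[C@H](O[Si](C)(C)C(C)(C)C)[C@@H]2O[C@]2(CC=C(C)C)C1=O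
F5 | step 8 | (2S,3S,4S)-4-[(tert-butyldimethylsilyl)oxy]-2,3-epoxy-2-(3-methylbut-2-en-1-yl)cyclohexan-1-one | C1C[C@H](O[Si](C)(C)C(C)(C)C)[C@@H]2O[C@]2(CC=C(C)C)C1=O
F6 | step 8 | (2S,3S,4S)-4-[(tert-butyldimethylsilyl)oxy]-2,3-epoxy-6-(3-methylbut-3-en-1-yn-1-yl)-2-(3-methylbut-2-en-1-yl)cyclohexan-1-one (C6 epimers) | C=C(C)C#CC1C[C@H](O[Si](C)(C)C(C)(C)C)[C@@H]2O[C@]2(CC=C(C)C)C1=O
F7 | step 8 | (2S,3S,4S)-2,3-epoxy-4-hydroxy-6-(3-methylbut-3-en-1-yn-1-yl)-2-(3-methylbut-2-en-1-yl)cyclohexan-1-one (C6 epimers) | C=C(C)C#CC1C[C@H](O)[C@@H]2O[C@]2(CC=C(C)C)C1=O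
F8 | step 6 | (1S,4S)-4-[(tert-butyldimethylsilyl)oxy]-2-iodo-1-(3-methoxy-4-methylpent-4-en-1-yn-1-yl)cyclopent-2-en-1-ol | O[C@]1(C#CC(OC)C(C)=C)C[C@H](O[Si](C)(C)C(C)(C)C)C=C1I
F9 | step 6 | (1R,4S)-4-[(tert-butyldimethylsilyl)oxy]-1-(3-methoxy-4-methylpent-4-en-1-yn-1-yl)-2-(3-methylbut-2-en-1-yl)cyclopent-2-en-1-ol | O[C@]1(C#CC(OC)C(C)=C)C[C@H](O[Si](C)(C)C(C)(C)C)C=C1CC=C(C)C
F10 | step 5 | (S)-2-allyl-4-[(tert-butyldimethylsilyl)oxy]cyclopent-2-en-1-one | O=C1C[C@H](O[Si](C)(C)C(C)(C)C)C=C1CC=C
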